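## Retrosynthetic overview

- **Feature.** In the flavanone half, O1–C8a–C4a–C4 of rings A and C becomes an ortho-quinone methide of the phloroglucinol ring A once C4=O is taken back to CH2. C2–C3 with ring B is then 4-vinylphenol.
- **Disconnection 1 (ring C of the flavanone half, formed last).** C4=O goes back to CH2, to be restored by benzylic oxidation. C3–C4 and O1–C2 are then cut together as an oxa-[4+2], and a chiral phosphoric acid sets C2 as S.
- **Disconnection 2.** The methide comes from a salicyl alcohol, made from a salicylaldehyde whose single free phenol is ortho to the C8–C8'' bond. That bond is cut by Suzuki–Miyaura coupling into an apigenin 8-boronate and a 3-iodosalicylaldehyde.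
- **Ring order.** The three rings of the flavone half arrive in apigenin, ring A of the flavanone half in 2,4,6-trihydroxybenzaldehyde and ring B in 4-acetoxystyrene. Ring C of the flavanone half is the only ring built.
- **Protecting groups.** Benzyl ethers and one benzyl carbonate are inert to the Brønsted acid and to DDQ. They leave together by neutral hydrogenolysis, so C2 sees neither acid nor base once C4 is a ketone.

Key step: step 11

Assumption (axis): the SMILES fixes only C2 and leaves the tetra-ortho-oxygenated C8–C8'' axis open, so the axis is built without control and both atropisomers of the (2S) compound are carried as the target.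

Catalyst sense: whichever enantiomer of the acid delivers 2S is the one used; the sense is to be checked on the first sample of 15, and the result fixes the choice.

## Route

**Step 1**
Reactants: 1 apigenin (5,7,4'-trihydroxyflavone)
Product: 2 5,7,4'-tri-O-benzylapigenin
Conditions: BnBr (5 equiv), K2CO3 (6 equiv), DMF, 80 °C
Reagents that add atoms: benzyl bromide, BrCc1ccccc1
Why: Williamson etherification; excess halide and heat are used so that the chelated 5-OH, the least reactive phenol, is alkylated too.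

**Step 2**
Reactants: 2 5,7,4'-tri-O-benzylapigenin
Product: 3 8-iodo-5,7,4'-tri-O-benzylapigenin
Conditions: NIS (1.1 equiv), TFA (20 mol %), CH2Cl2, 0 °C to rt, dark
Reagents that add atoms: N-iodosuccinimide, O=C1CCC(=O)N1I
Why: Electrophilic aromatic iodination; in fully O-alkylated 5,7-dioxygenated flavones C8, next to the tied-back ring oxygen, is more accessible than C6 between two benzyloxy groups, while ring B and C3 are deactivated by the pyranone.

**Step 3**
Reactants: 3 8-iodo-5,7,4'-tri-O-benzylapigenin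
Product: 4 5,7,4'-tri-O-benzylapigenin-8-boronic acid pinacol ester
Conditions: B2pin2 (1.5 equiv), PdCl2(dppf) (5 mol %), KOAc (3 equiv), 1,4-dioxane, 90 °C
Reagents that add atoms: bis(pinacolato)diboron, CC1(C)OB(OC1(C)C)B1OC(C)(C)C(C)(C)O1
Why: Miyaura borylation of an aryl iodide; acetate is too weak a base to start homocoupling, and the pyranone and benzyl ethers are inert.

**Step 4**
Reactants: 5 2,4,6-trihydroxybenzaldehyde
Product: 6 4,6-bis(benzyloxy)-2-hydroxybenzaldehyde
Conditions: BnBr (2.1 equiv), K2CO3 (2.2 equiv), DMF, rt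
Reagents that add atoms: benzyl bromide, BrCc1ccccc1
Why: Williamson etherification held at two equivalents; the last phenol is locked in a hydrogen bond to the formyl group and stays free.

**Step 5**
Reactants: 6 4,6-bis(benzyloxy)-2-hydroxybenzaldehyde
Product: 7 4,6-bis(benzyloxy)-2-hydroxy-3-iodobenzaldehyde
Conditions: NIS (1.05 equiv), TFA (10 mol %), CH2Cl2, 0 °C, dark
Reagents that add atoms: N-iodosuccinimide, O=C1CCC(=O)N1I
Why: Electrophilic aromatic iodination; C3 (ortho to the free OH, para to 6-OBn) is less crowded than C5 between two benzyloxy groups and is the usual halogenation site of 2-hydroxy-4,6-dialkoxyaryl carbonyl compounds.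

**Step 6**
Reactants: 7 4,6-bis(benzyloxy)-2-hydroxy-3-iodobenzaldehyde
Product: 8 4,6-bis(benzyloxy)-3-iodo-2-(methoxymethoxy)benzaldehyde
Conditions: MOMCl (1.5 equiv), K2CO3 (2 equiv), DMF, 0 °C to rt
Reagents that add atoms: chloromethyl methyl ether, COCCl
Why: O-alkylation to a MOM acetal orthogonal to benzyl, so that the hindered cross-coupling runs on a neutral, fully protected iodide and not on an electron-rich phenoxide.

**Step 7**
Reactants: 4 5,7,4'-tri-O-benzylapigenin-8-boronic acid pinacol ester; 8 4,6-bis(benzyloxy)-3-iodo-2-(methoxymethoxy)benzaldehyde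
Product: 9 4,6-bis(benzyloxy)-2-(methoxymethoxy)-3-(5,7,4'-tri-O-benzylapigenin-8-yl)benzaldehyde (axis racemic)
Conditions: 4 (1.4 equiv), Pd(OAc)2 (10 mol %), SPhos (20 mol %), K3PO4 (3 equiv), toluene/H2O (10:1), 100 °C
Reagents that add atoms: none
Why: Suzuki–Miyaura coupling; the bulky, electron-rich biarylphosphine is the established ligand type for tetra-ortho-substituted biaryls, and all four ortho groups here are small oxygen substituents.

**Step 8**
Reactants: 9 4,6-bis(benzyloxy)-2-(methoxymethoxy)-3-(5,7,4'-tri-O-benzylapigenin-8-yl)benzaldehyde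
Product: 10 4,6-bis(benzyloxy)-2-hydroxy-3-(5,7,4'-tri-O-benzylapigenin-8-yl)benzaldehyde (axis racemic)
Conditions: 2 M aq HCl, THF/iPrOH, 40 °C
Reagents that add atoms: none
Why: Acid hydrolysis of an acetal; the MOM ether ortho to the formyl group falls under conditions that leave aryl benzyl ethers and the flavone untouched.

**Step 9**
Reactants: 11 4-acetoxystyrene
Product: 12 4-vinylphenol
Conditions: K2CO3 (10 mol %), MeOH, 0 °C to rt; aq NH4Cl work-up; kept cold with a trace of BHT and used fresh
Reagents that add atoms: none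
Why: Base-catalysed transesterification of an aryl acetate, mild enough to avoid polymerisation of the styrene.

**Step 10**
Reactants: 10 4,6-bis(benzyloxy)-2-hydroxy-3-(5,7,4'-tri-O-benzylapigenin-8-yl)benzaldehyde
Product: 13 8-[4,6-bis(benzyloxy)-2-hydroxy-3-(hydroxymethyl)phenyl]-5,7,4'-tri-O-benzylapigenin (axis racemic)
Conditions: NaBH4 (1 equiv), THF/EtOH (4:1), 0 °C, 30 min; pH 7 phosphate buffer; concentrated cold and used the same day
Reagents that add atoms: none
Why: Borohydride reduction of the aldehyde; the vinylogous-ester carbonyl of the flavone is not attacked at 0 °C, and short contact with a neutral quench avoids ionisation or over-reduction of the very electron-rich benzyl alcohol.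

**Step 11**
Reactants: 13 8-[4,6-bis(benzyloxy)-2-hydroxy-3-(hydroxymethyl)phenyl]-5,7,4'-tri-O-benzylapigenin; 12 4-vinylphenol
Product: 15 (2S)-5,7-bis(benzyloxy)-2-(4-hydroxyphenyl)-8-(5,7,4'-tri-O-benzylapigenin-8-yl)chroman (both atropisomers), via ortho-quinone methide 14 (not isolated)
Conditions: TRIP [3,3'-bis(2,4,6-triisopropylphenyl)-1,1'-binaphthyl-2,2'-diyl hydrogen phosphate] (10 mol %; enantiomer chosen for the (2S)-chroman), 12 (3 equiv), 4 Å MS, toluene/CH2Cl2 (2:1), 0 °C; 13 added over 6 h by syringe pump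
Reagents that add atoms: none
Why: Proposed new method: the phosphoric acid protonates the benzylic OH of 13, water leaves because the C4 cation is stabilised by O1, 5-OBn and 7-OBn, and the resulting methide 14 stays hydrogen-bonded through O1 to P–OH while the P=O oxygen binds the phenolic OH of 12 and so raises the nucleophilicity of its vinyl terminus. The closest known reaction type is the chiral phosphoric acid catalysed inverse-demand oxa-Diels–Alder reaction of in situ formed, aryl-terminated ortho-quinone methides with hydroxystyrenes to 2-arylchromans; what is new is the bare CH2 terminus of the methide. Ring C closes as a six-membered ring in an intermolecular, concerted but asynchronous [4+2] mode in which C3–C4 runs ahead of O1–C2 (in the stepwise limit a 6-exo-trig attack of O1 on the para-quinone-methide-like C2). C2, the only new stereocentre, is set by the catalyst, which offers one face of the bound styrene to the methide inside the pocket of its 3,3'-aryl groups; the O1 to O4' gap of about 6 to 7 Å in the transition state can be bridged by one phosphate and two hydrogen bonds. The step needs head-to-tail regiochemistry, given by the polarity match of electrophilic C4 and nucleophilic C3, and closure on the right oxygen, given by the fact that 13 has no free phenol other than the one ortho to the C8–C8'' bond. Slow addition of 13 to an excess of 12 keeps 14 dilute, so that dimerisation and Friedel–Crafts attack at C6–H of a second molecule are outrun, and each antipode of the racemic axis gives its own (2S) atropisomer.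

**Step 12**
Reactants: 15 (2S)-5,7-bis(benzyloxy)-2-(4-hydroxyphenyl)-8-(5,7,4'-tri-O-benzylapigenin-8-yl)chroman
Product: 16 the 4'-O-benzyloxycarbonyl derivative of 15, (2S)
Conditions: CbzCl (1.3 equiv), K2CO3 (2 equiv), acetone, 0 °C to rt
Reagents that add atoms: benzyl chloroformate, O=C(Cl)OCc1ccccc1
Why: O-acylation with a chloroformate; the carbonate makes ring B electron-poor so that the coming hydride abstraction avoids C2–H, and it is hydrogenolysed later together with the benzyl ethers.

**Step 13**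
Reactants: 16 4'-O-Cbz (2S)-flavan
Product: 17 (2S,4RS)-flavan-4-ol: 16 with OH at C4, both C4 epimers
Conditions: DDQ (1.2 equiv), CH2Cl2/H2O (20:1), 0 °C to rt
Reagents that add atoms: water, O
Why: DDQ benzylic oxidation by hydride abstraction, the known way to functionalise C4 of 5,7-di-O-benzylated flavans; the C4 cation is stabilised by O1, 5-OBn and 7-OBn and is captured by water, while C2–H next to the carbonate-bearing ring B is much less hydridic.

**Step 14**
Reactants: 17 (2S,4RS)-flavan-4-ol
Product: 18 (2S)-5,7-bis(benzyloxy)-4'-(benzyloxycarbonyloxy)flavanone linked at C8 to C8'' of 5,7,4'-tri-O-benzylapigenin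
Conditions: nPr4N[RuO4] (10 mol %), NMO (2 equiv), 4 Å MS, CH2Cl2, rt
Reagents that add atoms: none
Why: Ley–Griffith oxidation converts both C4 epimers to one ketone under neutral conditions, so the acid-labile 4-ol does not ionise and no retro-oxa-Michael opening touches C2.

**Step 15**
Reactants: 18 protected (2S)-flavanone–flavone
Product: 19 target, (2S)-naringenin-(8→8'')-apigenin [(2S)-2,3-dihydrocupressuflavone]
Conditions: H2 (1 atm), Pd(OH)2/C, THF/MeOH (1:1), rt, stopped when uptake ends
Reagents that add atoms: none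
Why: Catalytic hydrogenolysis removes five aryl benzyl ethers and the benzyl carbonate (with loss of CO2) at neutral pH, which avoids the ring opening to the chalcone that would racemise C2; the flavone C2''=C3'' bond and the chelated C4 ketone are reduced far more slowly.

## Compound list

| No. | Name | SMILES | Role |
|---|---|---|---|
| 1 | apigenin | O=c1cc(-c2ccc(O)cc2)oc2cc(O)cc(O)c12 | starting material |
| 2 | 5,7,4'-tri-O-benzylapigenin | O=c1cc(-c2ccc(OCc3ccccc3)cc2)oc2cc(OCc3ccccc3)cc(OCc3ccccc3)c12 | intermediate |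
| 3 | 8-iodo-5,7,4'-tri-O-benzylapigenin | Ic1c(OCc2ccccc2)cc(OCc2ccccc2)c2c(=O)cc(-c3ccc(OCc4ccccc4)cc3)oc12 | intermediate |
| 4 | 5,7,4'-tri-O-benzylapigenin-8-boronic acid pinacol ester | CC1(C)OB(OC1(C)C)c1c(OCc2ccccc2)cc(OCc2ccccc2)c2c(=O)cc(-c3ccc(OCc4ccccc4)cc3)oc12 | intermediate |
| 5 | 2,4,6-trihydroxybenzaldehyde | O=Cc1c(O)cc(O)cc1O | starting material |
| 6 | 4,6-bis(benzyloxy)-2-hydroxybenzaldehyde | O=Cc1c(O)cc(OCc2ccccc2)cc1OCc1ccccc1 | intermediate |
| 7 | 4,6-bis(benzyloxy)-2-hydroxy-3-iodobenzaldehyde | O=Cc1c(O)c(I)c(OCc2ccccc2)cc1OCc1ccccc1 | intermediate |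
| 8 | 4,6-bis(benzyloxy)-3-iodo-2-(methoxymethoxy)benzaldehyde | O=Cc1c(OCOC)c(I)c(OCc2ccccc2)cc1OCc1ccccc1 | intermediate |
| 9 | 4,6-bis(benzyloxy)-2-(methoxymethoxy)-3-(5,7,4'-tri-O-benzylapigenin-8-yl)benzaldehyde | O=Cc1c(OCOC)c(-c2c(OCc3ccccc3)cc(OCc3ccccc3)c3c(=O)cc(-c4ccc(OCc5ccccc5)cc4)oc23)c(OCc2ccccc2)cc1OCc1ccccc1 | intermediate |
| 10 | 4,6-bis(benzyloxy)-2-hydroxy-3-(5,7,4'-tri-O-benzylapigenin-8-yl)benzaldehyde | O=Cc1c(O)c(-c2c(OCc3ccccc3)cc(OCc3ccccc3)c3c(=O)cc(-c4ccc(OCc5ccccc5)cc4)oc23)c(OCc2ccccc2)cc1OCc1ccccc1 | intermediate |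
| 11 | 4-acetoxystyrene | C=Cc1ccc(OC(C)=O)cc1 | starting material |
| 12 | 4-vinylphenol | C=Cc1ccc(O)cc1 | intermediate |
| 13 | 8-[4,6-bis(benzyloxy)-2-hydroxy-3-(hydroxymethyl)phenyl]-5,7,4'-tri-O-benzylapigenin | OCc1c(O)c(-c2c(OCc3ccccc3)cc(OCc3ccccc3)c3c(=O)cc(-c4ccc(OCc5ccccc5)cc4)oc23)c(OCc2ccccc2)cc1OCc1ccccc1 | intermediate |
| 14 | 3,5-bis(benzyloxy)-6-methylidene-2-(5,7,4'-tri-O-benzylapigenin-8-yl)cyclohexa-2,4-dien-1-one (ortho-quinone methide, not isolated) | C=C1C(=O)C(-c2c(OCc3ccccc3)cc(OCc3ccccc3)c3c(=O)cc(-c4ccc(OCc5ccccc5)cc4)oc23)=C(OCc2ccccc2)C=C1OCc1ccccc1 | intermediate |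
| 15 | (2S)-5,7-bis(benzyloxy)-2-(4-hydroxyphenyl)-8-(5,7,4'-tri-O-benzylapigenin-8-yl)chroman | C1C[C@@H](c2ccc(O)cc2)Oc2c1c(OCc1ccccc1)cc(OCc1ccccc1)c2-c1c(OCc2ccccc2)cc(OCc2ccccc2)c2c(=O)cc(-c3ccc(OCc4ccccc4)cc3)oc12 | intermediate |
| 16 | 4'-O-benzyloxycarbonyl derivative of 15, (2S) | C1C[C@@H](c2ccc(OC(=O)OCc3ccccc3)cc2)Oc2c1c(OCc1ccccc1)cc(OCc1ccccc1)c2-c1c(OCc2ccccc2)cc(OCc2ccccc2)c2c(=O)cc(-c3ccc(OCc4ccccc4)cc3)oc12 | intermediate |
| 17 | (2S,4RS)-flavan-4-ol derived from 16 | OC1C[C@@H](c2ccc(OC(=O)OCc3ccccc3)cc2)Oc2c1c(OCc1ccccc1)cc(OCc1ccccc1)c2-c1c(OCc2ccccc2)cc(OCc2ccccc2)c2c(=O)cc(-c3ccc(OCc4ccccc4)cc3)oc12 | intermediate |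
| 18 | (2S)-5,7-bis(benzyloxy)-4'-(benzyloxycarbonyloxy)flavanone, 8-linked to C8'' of 5,7,4'-tri-O-benzylapigenin | O=C1C[C@@H](c2ccc(OC(=O)OCc3ccccc3)cc2)Oc2c1c(OCc1ccccc1)cc(OCc1ccccc1)c2-c1c(OCc2ccccc2)cc(OCc2ccccc2)c2c(=O)cc(-c3ccc(OCc4ccccc4)cc3)oc12 | intermediate |
| 19 | (2S)-naringenin-(8→8'')-apigenin, CNP0339995.1 | O=C1C[C@@H](c2ccc(O)cc2)Oc2c1c(O)cc(O)c2-c1c(O)cc(O)c2c(=O)cc(-c3ccc(O)cc3)oc12 | target |

## Step count

- Total step count: 15.
- Longest linear sequence: 11 steps (steps 1–3, 7, 8, 10–15; the branch through steps 4–6 is equally long).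

## Steps most likely to fail

**Step 11.**
- The methide may be used up by dimerisation, or by attack of the nucleophilic C6–H position of a second molecule, before it meets the styrene.
- The acid may start cationic oligomerisation of 12.
- The bare CH2 terminus may give the catalyst too little grip for good facial discrimination. This is more likely because one antipode of the racemic axis is a mismatched case.

The fallback uses known chemistry, sets C2 by reduction and closes O1–C2 by substitution. It sets out from 10. Claisen–Schmidt condensation of 10 with purchased 4-(methoxymethoxy)acetophenone (Ba(OH)2, MeOH/THF, 40 °C) should give the (E)-enone F1. Hydrogenation of its C=C bond with RhCl(PPh3)3 and H2 spares the benzyl ethers and the flavone and gives the saturated ketone F2. Noyori transfer hydrogenation with RuCl(p-cymene)[(R,R)-TsDPEN] in HCO2H/Et3N gives the (R)-benzylic alcohol F3. Intramolecular Mitsunobu etherification (PPh3, DIAD, THF, 0 °C) closes the ring with inversion to the (2S)-4'-O-MOM flavan F4. Short treatment with dilute HCl in aqueous THF removes the MOM group, and the sequence comes back to the route at 15.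

**Step 13.**
- The C4 cation may lose H3 and be oxidised further toward the flavylium or flavone level.
- Hydride abstraction may compete at C2.

Either process erases the stereocentre. The fallback brings the C4 oxygen in with the methide, so no CH2 has to be oxidised. It sets out from 10. Treatment of 10 with HC(OMe)3, 12 and the chiral acid of step 11 (or its N-triflylphosphoramide analogue if more acidity is needed), in either case of the handedness required for 2S, turns the formyl group in the flask into the methoxy-substituted ortho-quinone methide F5. Compound 12 traps F5 in the same [4+2] sense to give the (2S)-4-methoxyflavan F6 as C4 epimers. The racemic acid-catalysed union of salicylaldehydes, orthoformate and alkenes to 4-alkoxychromans is the reaction type behind this. CbzCl and K2CO3 then give the carbonate F7. PPTS in THF/H2O exchanges the doubly activated benzylic methoxy group for OH, which returns to the route at 17.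

**Step 7.**
- Protodeboronation of the di-ortho-oxygenated boronate may outrun the coupling.
- Transmetallation and reductive elimination at the tetra-ortho-substituted axis may be too slow.

The fallback forms the hindered bond by ligand coupling on tetravalent lead in place of palladium catalysis, and it makes steps 4–6 and 8 unnecessary. It sets out from 4. Oxidative cleavage of the pinacol ester (NaIO4, NH4OAc, acetone/H2O) gives the boronic acid F8. Boron–lead exchange with Pb(OAc)4 and catalytic Hg(OAc)2 in CHCl3 gives the aryllead triacetate F9. Pinhey arylation of purchased 3,5-bis(benzyloxy)phenol (used in excess, CHCl3/pyridine, 40 °C) joins the rings ortho to the phenol and gives the 2-arylphenol F10. Casnati–Skattebøl ortho-formylation (MgCl2, Et3N, paraformaldehyde, MeCN, reflux) at the only free position next to the OH comes back to the route at 10.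

## Further compounds

F1 | step 11 | (E)-3-[4,6-bis(benzyloxy)-2-hydroxy-3-(5,7,4'-tri-O-benzylapigenin-8-yl)phenyl]-1-[4-(methoxymethoxy)phenyl]prop-2-en-1-one | COCOc1ccc(cc1)C(=O)/C=C/c1c(O)c(-c2c(OCc3ccccc3)cc(OCc3ccccc3)c3c(=O)cc(-c4ccc(OCc5ccccc5)cc4)oc23)c(OCc2ccccc2)cc1OCc1ccccc1
F2 | step 11 | 3-[4,6-bis(benzyloxy)-2-hydroxy-3-(5,7,4'-tri-O-benzylapigenin-8-yl)phenyl]-1-[4-(methoxymethoxy)phenyl]propan-1-one | COCOc1ccc(cc1)C(=O)CCc1c(O)c(-c2c(OCc3ccccc3)cc(OCc3ccccc3)c3c(=O)cc(-c4ccc(OCc5ccccc5)cc4)oc23)c(OCc2ccccc2)cc1OCc1ccccc1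
F3 | step 11 | (1R)-3-[4,6-bis(benzyloxy)-2-hydroxy-3-(5,7,4'-tri-O-benzylapigenin-8-yl)phenyl]-1-[4-(methoxymethoxy)phenyl]propan-1-ol | COCOc1ccc(cc1)[C@H](O)CCc1c(O)c(-c2c(OCc3ccccc3)cc(OCc3ccccc3)c3c(=O)cc(-c4ccc(OCc5ccccc5)cc4)oc23)c(OCc2ccccc2)cc1OCc1ccccc1
F4 | step 11 | (2S)-5,7-bis(benzyloxy)-2-[4-(methoxymethoxy)phenyl]-8-(5,7,4'-tri-O-benzylapigenin-8-yl)chroman | C1C[C@@H](c2ccc(OCOC)cc2)Oc2c1c(OCc1ccccc1)cc(OCc1ccccc1)c2-c1c(OCc2ccccc2)cc(OCc2ccccc2)c2c(=O)cc(-c3ccc(OCc4ccccc4)cc3)oc12
F5 | step 13 | 3,5-bis(benzyloxy)-6-(methoxymethylidene)-2-(5,7,4'-tri-O-benzylapigenin-8-yl)cyclohexa-2,4-dien-1-one (not isolated) | COC=C1C(=O)C(-c2c(OCc3ccccc3)cc(OCc3ccccc3)c3c(=O)cc(-c4ccc(OCc5ccccc5)cc4)oc23)=C(OCc2ccccc2)C=C1OCc1ccccc1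
F6 | step 13 | (2S,4RS)-5,7-bis(benzyloxy)-2-(4-hydroxyphenyl)-4-methoxy-8-(5,7,4'-tri-O-benzylapigenin-8-yl)chroman | COC1C[C@@H](c2ccc(O)cc2)Oc2c1c(OCc1ccccc1)cc(OCc1ccccc1)c2-c1c(OCc2ccccc2)cc(OCc2ccccc2)c2c(=O)cc(-c3ccc(OCc4ccccc4)cc3)oc12
F7 | step 13 | 4'-O-benzyloxycarbonyl derivative of F6 | COC1C[C@@H](c2ccc(OC(=O)OCc3ccccc3)cc2)Oc2c1c(OCc1ccccc1)cc(OCc1ccccc1)c2-c1c(OCc2ccccc2)cc(OCc2ccccc2)c2c(=O)cc(-c3ccc(OCc4ccccc4)cc3)oc12
F8 | step 7 | 5,7,4'-tri-O-benzylapigenin-8-boronic acid | OB(O)c1c(OCc2ccccc2)cc(OCc2ccccc2)c2c(=O)cc(-c3ccc(OCc4ccccc4)cc3)oc12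
F9 | step 7 | (5,7,4'-tri-O-benzylapigenin-8-yl)lead triacetate | CC(=O)O[Pb](OC(C)=O)(OC(C)=O)c1c(OCc2ccccc2)cc(OCc2ccccc2)c2c(=O)cc(-c3ccc(OCc4ccccc4)cc3)oc12
F10 | step 7 | 3,5-bis(benzyloxy)-2-(5,7,4'-tri-O-benzylapigenin-8-yl)phenol | Oc1cc(OCc2ccccc2)cc(OCc2ccccc2)c1-c1c(OCc2ccccc2)cc(OCc2ccccc2)c2c(=O)cc(-c3ccc(OCc4ccccc4)cc3)oc12
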